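At early times the flask holds substrate and partner at their charges, so I can price each route of the substrate before any product interferes.

all flasks: substrate 43 mM; partner 40.8 mM; time 30 h
- grey: temperature 25 °C
- green: temperature 35 °C
- teal: temperature 45 °C

    substrate + by-product → side product (k1 = 0.30 M⁻¹ h⁻¹, Ea1 = 68.0 kJ mol⁻¹)
    substrate ⇌ dormant form (K2 = 22, k2 = 0.048 h⁻¹, Ea2 = 99.0 kJ mol⁻¹, ΔH2 = −1.00 kJ mol⁻¹)
    2 substrate → self-condensation product (k3 = 0.44 M⁻¹ h⁻¹, Ea3 = 79.0 kJ mol⁻¹)
    substrate + partner → other mono adduct + by-product (k4 = 0.96 M⁻¹ h⁻¹, Ea4 = 69.0 kJ mol⁻¹)
    substrate + partner → mono adduct + by-product (k5 = 2.8 M⁻¹ h⁻¹, Ea5 = 77.0 kJ mol⁻¹)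
    partner + other mono adduct → bis adduct + by-product (k6 = 0.47 M⁻¹ h⁻¹, Ea6 = 54.0 kJ mol⁻¹)
    partner + mono adduct → bis adduct + by-product (k7 = 6.3 M⁻¹ h⁻¹, Ea7 = 54.0 kJ mol⁻¹)
    (constants at 25 °C)

* which of these there is most of at the end, counted by the substrate in it, grey (mono adduct / substrate / bis adduct / side product / other mono adduct)
* which of these there is most of at the end, counted by the substrate in it, green (mono adduct / substrate / bis adduct / side product / other mono adduct)
* which of these there is most of at the end, counted by the substrate in it, teal (mono adduct / substrate / bis adduct / side product / other mono adduct)
* final amount of the leader among these, as a percentage of the substrate charged, in grey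
* final amount of the leader among these, as a percentage of the substrate charged, in green
* final amount of the leader among these, as a percentage of the substrate charged, in teal

- a species is counted by the substrate in it: one self-condensation product counts as two
- a doubled species enters its step squared and goes two at a time
- all constants are for 25 °C and move with temperature by the activation energies and enthalpies

1. I freeze substrate and partner at their charges. Each route out of the substrate is then pseudo-first-order. The by-product route starts at zero and the way back from dormant form is left out, so the routes sum to 0.239 h⁻¹ in grey, 0.692 h⁻¹ in green and 1.90 h⁻¹ in teal.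

2. In grey, 64.1 % of that sum is first addition of partner. I call this the capture share: the fraction of the charge I expect to end up in adducts. It is 59.2 % in green and 54.2 % in teal.

3. A first estimate, the mono route: partner adds to mono adduct faster than to other mono adduct, so I count the mono route as the supply of bis adduct. That gives 47.7 % in grey, 45.3 % in green and 42.3 % in teal.

4. A second estimate, the ledger: the partner charge is 94.9 % of the substrate charge. A first adduct holds one partner and a bis adduct two, so the bis fraction equals partner used minus the fraction in adducts. Supposing partner spent and adducts at the capture share, I put the bis fraction at the partner charge minus the capture share. This is an estimate and no limit: unspent partner lowers it, and a capture below my frozen share raises it.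

5. Neither estimate is a limit the flask must obey, but I commit to the smaller, which in grey is the ledger, and likewise in green and teal. That gives 30.8 %, 35.6 % and 40.7 %, and the leader is bis adduct in grey. Green and teal give bis adduct and bis adduct.

6. The forecast names bis adduct at 31 %, 38 % and 40 %, saying “the bis yield rises only modestly”, and its grey value stands level with my ledger estimate and under my mono-route estimate.

The flasks give bis adduct at 31.7 % in grey, 37.1 % in green and 40.1 % in teal. At 30.0 h, grey still holds 12 % of its partner. Left for 300 h, grey keeps 0.494 % of its partner and reaches 41.1 % bis adduct, above my ledger estimate and below the mono-route part 47.7 % of the capture share.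

Now take a neighbour flask, grey with 69 mM of partner. The capture share becomes 75.1 %, the ledger gives 85.3 %, and the mono route gives 56.0 %, so the smaller estimate is now the mono route. That flask ends at 53.8 % bis adduct with 23 % of its partner unbound.

All constants were set for the occasion.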